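Everything rests on cutting the C7–C11 bond that joins the side chain to the seven-membered ring. The feature exploited is that C11, an acyclic tertiary carbinol bearing methyl, hydroxyl and the oxidised carbon C12, sits next to the ring methine C7, and the ring fusion gives no dependable bias for this pair. With a temporary ketone at C8, a copper bis(oxazoline)-catalysed Mukaiyama aldol addition of the C7=C8 trimethylsilyl enol ether to methyl pyruvate forms C7–C11 and sets both centres at once. Its precursor is the cis-fused five/seven bicycle with the 1,10-diol as acetonide, the enol silane being generated regiospecifically by 1,4-reduction of the C6=C7 enone.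

Key step: step 15

Remark: guaiane numbering is used for all bicyclic compounds (C1 and C5 at the ring fusion, methyl groups on C4 and C10, side chain on C7); α is the face of 5-H, so the target is the 1α,10α,11-triol with 4β-methyl and a 7β side chain, (1S,4S,5S,7R,10R,11R).
Remark: the carbon that becomes C8 is carried as both epimers in compounds 5–16 and again in 23–26; it is sp2 in 17–22 and a CH2 group from 27 on, so it never affects the configuration of the target.
Remark: the (R,R) ligand is specified in step 15 because the 11R carbinol requires bond formation on the re face of the pyruvate ketone; absolute configuration enters the route in step 5.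
Remark: the target is taken to be the free hydrogen sulfate as drawn.

Step 1
Reactants: 1 3-methylcyclopent-2-en-1-one
Product: 2 2-iodo-3-methylcyclopent-2-en-1-one
Conditions: I2, pyridine/CH2Cl2, 0 °C → rt
Reagents that add atoms: iodine, II
Why: α-Iodination of the enone by pyridine addition, iodination of the enolate and loss of pyridine puts iodine on C2 (the future C5) and prepares the ring for cross-coupling; no stereocentre is formed.

Step 2
Reactants: 3 ethyl 2-(2-methyl-1,3-dioxolan-2-yl)acetate
Product: 5 rac-1-(2-methyl-1,3-dioxolan-2-yl)but-3-en-2-ol, via ketal aldehyde 4 (not isolated)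
Conditions: DIBAL-H (1.05 equiv), CH2Cl2, −78 °C; then CH2=CHMgBr, THF, −78 → 0 °C
Reagents that add atoms: vinylmagnesium bromide, C=C[Mg]Br
Why: Half-reduction of the ester gives an aluminium hemiacetal that releases the aldehyde in the presence of the Grignard reagent (one-pot reduction/1,2-addition), giving the allylic alcohol that carries C6–C10; its carbinol (future C8) is left uncontrolled on purpose because it becomes a carbonyl in step 13.

Step 3
Reactants: 5 rac-1-(2-methyl-1,3-dioxolan-2-yl)but-3-en-2-ol
Product: 6 rac-tert-butyldimethylsilyl ether of 5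
Conditions: TBSCl, imidazole, DMF, rt
Reagents that add atoms: tert-butyldimethylsilyl chloride, CC(C)(C)[Si](C)(C)Cl
Why: Imidazole-mediated silylation of a secondary alcohol masks the C8 oxygen so that it neither directs the hydrogenation of step 6 nor takes part in the carbonyl coupling of step 9.

Step 4
Reactants: 6 rac-silyl ether; 2 2-iodo-3-methylcyclopent-2-en-1-one
Product: 8 2-[3-(tert-butyldimethylsilyloxy)-4-(2-methyl-1,3-dioxolan-2-yl)butyl]-3-methylcyclopent-2-en-1-one, via alkylborane 7 (not isolated)
Conditions: 9-BBN, THF, rt; then 2, Pd(dppf)Cl2 (5 mol %), AsPh3, Cs2CO3, DMF/H2O, rt → 50 °C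
Reagents that add atoms: none
Why: B-alkyl Suzuki–Miyaura coupling: 9-BBN adds anti-Markovnikov to the terminal alkene and palladium transfers the primary alkyl group to the 2-iodoenone, forming C5–C6 on a substrate class (2-iodocycloalkenones) for which this coupling is established.

Step 5
Reactants: 8 cyclopentenone
Product: 9 (1S)-2-[3-(tert-butyldimethylsilyloxy)-4-(2-methyl-1,3-dioxolan-2-yl)butyl]-3-methylcyclopent-2-en-1-ol
Conditions: (R)-2-methyl-CBS-oxazaborolidine (20 mol %), BH3·SMe2, THF, −30 °C
Reagents that add atoms: none
Why: Corey–Bakshi–Shibata reduction: the oxazaborolidine binds the ketone with the substituted alkenyl flank as the large group and delivers hydride to one face, which should give the (S)-allylic alcohol; this carbinol is the only source of absolute configuration for C4 and C5.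

Step 6
Reactants: 9 (S)-allylic alcohol
Product: 10 (1S,2S,3S)-2-[3-(tert-butyldimethylsilyloxy)-4-(2-methyl-1,3-dioxolan-2-yl)butyl]-3-methylcyclopentan-1-ol (OH trans to the side chain, side chain cis to methyl)
Conditions: H2 (1 atm), [Ir(cod)(PCy3)(py)]PF6 (10 mol %), CH2Cl2, 0 °C → rt
Reagents that add atoms: none
Why: Hydroxyl-directed homogeneous hydrogenation: the cationic iridium centre is held by the allylic OH and adds H2 to the tetrasubstituted C4=C5 bond from the hydroxyl face, so 4-H and 5-H are cis to OH and the methyl group and the side chain end up cis to each other.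

Step 7
Reactants: 10 cyclopentanol ketal
Product: 11 (1S,2S,3S)-3-methyl-2-[5-oxo-3-(tert-butyldimethylsilyloxy)hexyl]cyclopentan-1-ol
Conditions: PPTS, acetone/H2O, 45 °C
Reagents that add atoms: water, O
Why: Acid-catalysed transketalisation to acetone frees the methyl ketone (C10 with its methyl C14) under conditions that a secondary TBS ether tolerates.

Step 8
Reactants: 11 hydroxy ketone
Product: 12 (2S,3S)-3-methyl-2-[5-oxo-3-(tert-butyldimethylsilyloxy)hexyl]cyclopentan-1-one (cis)
Conditions: Dess–Martin periodinane, NaHCO3, CH2Cl2, 0 °C → rt; used crude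
Reagents that add atoms: none
Why: Dess–Martin oxidation under bicarbonate buffer converts the C1 carbinol into the ketone without enolising it, so the less stable cis C4/C5 relationship is kept; the diketone is used at once.

Step 9
Reactants: 12 cis-diketone
Product: 13 (4S,5S)-8-(tert-butyldimethylsilyloxy)-11,12,13-trinorguai-1(10)-ene
Conditions: TiCl3(DME)1.5, zinc–copper couple, DME, reflux, slow addition of 12
Reagents that add atoms: none
Why: Intramolecular McMurry coupling: low-valent titanium joins the two ketones as a titanium pinacolate and deoxygenates it to the tetrasubstituted C1=C10 alkene, closing the seven-membered ring; C1 becomes sp2, so ring fusion and diol geometry are left to step 10, and the fast pinacolate formation leaves little time for C5 to epimerise.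

Step 10
Reactants: 13 tetrasubstituted alkene
Product: 14 (1S,4S,5S,10R)-8-(tert-butyldimethylsilyloxy)-11,12,13-trinorguaiane-1,10-diol (1α,10α-diol)
Conditions: OsO4 (5 mol %), N-methylmorpholine N-oxide, MeSO2NH2, acetone/t-BuOH/H2O, 40 °C
Reagents that add atoms: N-methylmorpholine N-oxide, C[N+]1([O-])CCOCC1; water, O (both oxygens are passed on by OsO4, which is re-formed from these)
Why: Osmium-catalysed syn-dihydroxylation: the [3+2] addition of OsO4 should occur on the α face, because the β face carries C6 (held there by the 5α-H ring fusion) and the 4β-methyl group, which sets C1 and C10 together as the cis-diol cis to 5-H.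

Step 11
Reactants: 14 diol
Product: 15 1,10-acetonide of 14
Conditions: 2-methoxypropene, PPTS (cat.), CH2Cl2, 0 °C → rt
Reagents that add atoms: 2-methoxypropene, COC(C)=C
Why: Acid-catalysed ketalisation with an enol ether ties the cis 1,10-diol into a dioxolane that is inert to the base, hydride and Lewis acid steps that follow.

Step 12
Reactants: 15 silyl ether acetonide
Product: 16 (1S,4S,5S,10R)-1,10-(isopropylidenedioxy)-11,12,13-trinorguaian-8-ol
Conditions: TBAF, THF, rt
Reagents that add atoms: none
Why: Fluoride-induced cleavage of the Si–O bond frees the C8 alcohol and leaves the acetonide untouched.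

Step 13
Reactants: 16 C8 alcohol
Product: 18 (1S,4S,5R,10R)-1,10-(isopropylidenedioxy)-11,12,13-trinorguai-6-en-8-one (same spatial arrangement; the C5 descriptor changes with the double bond), via saturated ketone 17 (not isolated)
Conditions: 2-iodoxybenzoic acid (3 equiv), DMSO/fluorobenzene, 70 °C
Reagents that add atoms: none
Why: Oxidation of the alcohol by 2-iodoxybenzoic acid is followed in the same pot by dehydrogenation of the ketone by the same reagent; only C7–C6 can be desaturated because C10 is quaternary, so a single enone is formed and both C8 epimers converge.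

Step 14
Reactants: 18 enone
Product: 19 (1S,4S,5S,10R)-1,10-(isopropylidenedioxy)-8-(trimethylsilyloxy)-11,12,13-trinorguai-7-ene
Conditions: [(Ph3P)CuH]6 (0.25 equiv), Me3SiCl (3 equiv), THF, −40 → 0 °C; filtration through Et3N-washed silica
Reagents that add atoms: chlorotrimethylsilane, C[Si](C)(C)Cl
Why: Conjugate reduction by the copper hydride with trapping of the copper enolate by Me3SiCl (1,4-hydrometalation/O-silylation) fixes the enol double bond at C7=C8 through the position of the enone, which deprotonation of the ketone could not guarantee; the filtration removes phosphine before the copper catalysis of step 15.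

Step 15
Reactants: 19 enol silane; 20 methyl pyruvate
Product: 22 methyl (1S,4S,5S,7R,10R,11R)-11-hydroxy-1,10-(isopropylidenedioxy)-8-oxoguaian-12-oate, via silyl ether 21 (not isolated)
Conditions: Cu(OTf)2 (10 mol %), 2,2'-(propane-2,2-diyl)bis[(4R)-4-tert-butyl-4,5-dihydrooxazole] (11 mol %), THF, −78 °C; then 1 M HCl, THF, 0 °C
Reagents that add atoms: none
Why: The copper complex holds methyl pyruvate as a five-membered chelate through ketone and ester oxygen on the divalent copper centre, the enol silane adds to the activated ketone through an open transition state and the silyl group moves to the new alkoxide, which frees the catalyst (Mukaiyama aldol addition; the closest known reaction is the copper bis(oxazoline)-catalysed addition of ketone- and thioester-derived enol silanes to pyruvate esters). No ring is closed. C11 is set by the ligand: with the (R,R) antipode the tert-butyl groups cover the si face of the ketone, so C7 bonds to the re face and the carbinol has the 11R arrangement of the target. C7 is set by the relative topicity of the open transition state, in which the small 7-H lies over the chelate ring and C6 points away from it (syn adduct); combined with the re face of pyruvate this means bond formation on the β face of the enol silane, which is also the face remote from the dioxolane. The step needs site selectivity (only C7 can react, secured by the way the enol silane was made), syn diastereoselectivity and enantioface selectivity at the ketone (both secured by the catalyst, whose sense should override a modest intrinsic bias of the bicycle). Mild acid then hydrolyses the silyl ether without opening the hindered acetonide.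

Step 16
Reactants: 22 aldol adduct
Product: 23 (1S,4S,5S,7S,10R,11R)-1,10-(isopropylidenedioxy)guaiane-8,11,12-triol (C8 epimers; same spatial arrangement at C7)
Conditions: LiAlH4, THF, −78 → 0 °C
Reagents that add atoms: none
Why: Hydride reduction with LiAlH4 takes the C8 ketone to the alcohol and the ester to the primary alcohol C12 in one operation; ketone reduction is faster than retro-aldol cleavage of the alkoxide, C7 is no longer epimerisable afterwards, and the C8 configuration is irrelevant because this oxygen is removed in step 19.

Step 17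
Reactants: 23 triol
Product: 24 1,10:11,12-bis(isopropylidenedioxy)guaian-8-ol
Conditions: 2,2-dimethoxypropane, PPTS (cat.), CH2Cl2, rt
Reagents that add atoms: 2,2-dimethoxypropane, COC(C)(C)OC
Why: Acid-catalysed transketalisation should select the primary/tertiary 1,2-diol at C11/C12 as the five-membered dioxolane and leave the hindered secondary C8 hydroxyl free.

Step 18
Reactants: 24 bis-acetonide alcohol
Product: 26 O-[1,10:11,12-bis(isopropylidenedioxy)guaian-8-yl] S-methyl dithiocarbonate, via sodium xanthate 25 (not isolated)
Conditions: NaH, imidazole (cat.), THF, 0 °C; CS2; then MeI, rt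
Reagents that add atoms: carbon disulfide, S=C=S; iodomethane, CI
Why: Xanthate formation (alkoxide addition to CS2, then S-methylation) activates the only free hydroxyl, at C8, for radical cleavage.

Step 19
Reactants: 26 xanthate
Product: 27 (1S,4S,5S,7R,10R,11R)-1,10:11,12-bis(isopropylidenedioxy)guaiane
Conditions: Bu3SnH, AIBN (cat.), toluene, 100 °C
Reagents that add atoms: none
Why: Barton–McCombie deoxygenation: the stannyl radical adds to the thiocarbonyl group, the C8–O bond fragments and the secondary C8 radical takes hydrogen from Bu3SnH; C8 is not a stereocentre in the product and C7 is untouched.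

Step 20
Reactants: 27 bis-acetonide
Product: 28 (1S,4S,5S,7R,10R,11R)-guaiane-1,10,11,12-tetraol
Conditions: 1 M HCl, THF/MeOH, 40 °C
Reagents that add atoms: none
Why: Acid hydrolysis of both acetonides under mild aqueous conditions frees the three tertiary hydroxyls and the primary one without ionising the tertiary carbinols.

Step 21
Reactants: 28 tetraol
Product: 30 (1S,4S,5S,7R,10R,11R)-1,10,11-trihydroxyguaian-12-yl hydrogen sulfate (CNP0315443.2), via pyridinium sulfate 29 (not isolated)
Conditions: SO3·pyridine (1.5 equiv), pyridine, 0 °C → rt; then sulfonic acid cation-exchange resin (H+ form), MeOH/H2O, 0 °C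
Reagents that add atoms: sulfur trioxide–pyridine complex, [O-]S(=O)(=O)[n+]1ccccc1
Why: O-Sulfation with the sulfur trioxide–pyridine complex is selective for the unhindered primary hydroxyl at C12 over the three tertiary ones, and cation exchange on the acid resin converts the pyridinium salt into the hydrogen sulfate, which is kept cold.

Compound list
1 | 3-methylcyclopent-2-en-1-one | CC1=CC(=O)CC1 | starting material
2 | 2-iodo-3-methylcyclopent-2-en-1-one | CC1=C(I)C(=O)CC1 | intermediate
3 | ethyl 2-(2-methyl-1,3-dioxolan-2-yl)acetate | CCOC(=O)CC1(C)OCCO1 | starting material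
4 | 2-(2-methyl-1,3-dioxolan-2-yl)acetaldehyde | O=CCC1(C)OCCO1 | intermediate (not isolated)
5 | rac-1-(2-methyl-1,3-dioxolan-2-yl)but-3-en-2-ol | C=CC(O)CC1(C)OCCO1 | intermediate
6 | rac-tert-butyldimethyl{[1-(2-methyl-1,3-dioxolan-2-yl)but-3-en-2-yl]oxy}silane | C=CC(O[Si](C)(C)C(C)(C)C)CC1(C)OCCO1 | intermediate
7 | 9-[3-(tert-butyldimethylsilyloxy)-4-(2-methyl-1,3-dioxolan-2-yl)butyl]-9-borabicyclo[3.3.1]nonane | CC1(CC(CCB2C3CCCC2CCC3)O[Si](C)(C)C(C)(C)C)OCCO1 | intermediate (not isolated)
8 | 2-[3-(tert-butyldimethylsilyloxy)-4-(2-methyl-1,3-dioxolan-2-yl)butyl]-3-methylcyclopent-2-en-1-one (racemic at the silyloxy carbon) | CC1=C(CCC(O[Si](C)(C)C(C)(C)C)CC2(C)OCCO2)C(=O)CC1 | intermediate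
9 | (1S)-2-[3-(tert-butyldimethylsilyloxy)-4-(2-methyl-1,3-dioxolan-2-yl)butyl]-3-methylcyclopent-2-en-1-ol (both epimers at the silyloxy carbon) | CC1=C(CCC(O[Si](C)(C)C(C)(C)C)CC2(C)OCCO2)[C@@H](O)CC1 | intermediate
10 | (1S,2S,3S)-2-[3-(tert-butyldimethylsilyloxy)-4-(2-methyl-1,3-dioxolan-2-yl)butyl]-3-methylcyclopentan-1-ol | C[C@H]1CC[C@H](O)[C@H]1CCC(O[Si](C)(C)C(C)(C)C)CC2(C)OCCO2 | intermediate
11 | (1S,2S,3S)-3-methyl-2-[5-oxo-3-(tert-butyldimethylsilyloxy)hexyl]cyclopentan-1-ol | C[C@H]1CC[C@H](O)[C@H]1CCC(O[Si](C)(C)C(C)(C)C)CC(C)=O | intermediate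
12 | (2S,3S)-3-methyl-2-[5-oxo-3-(tert-butyldimethylsilyloxy)hexyl]cyclopentan-1-one | C[C@H]1CCC(=O)[C@H]1CCC(O[Si](C)(C)C(C)(C)C)CC(C)=O | intermediate
13 | (4S,5S)-8-(tert-butyldimethylsilyloxy)-11,12,13-trinorguai-1(10)-ene | C[C@H]1CCC2=C(C)CC(O[Si](C)(C)C(C)(C)C)CC[C@@H]12 | intermediate
14 | (1S,4S,5S,10R)-8-(tert-butyldimethylsilyloxy)-11,12,13-trinorguaiane-1,10-diol | C[C@H]1CC[C@]2(O)[C@H]1CCC(O[Si](C)(C)C(C)(C)C)C[C@@]2(C)O | intermediate
15 | (1S,4S,5S,10R)-8-(tert-butyldimethylsilyloxy)-1,10-(isopropylidenedioxy)-11,12,13-trinorguaiane | C[C@H]1CC[C@]2(OC3(C)C)[C@H]1CCC(O[Si](C)(C)C(C)(C)C)C[C@@]2(C)O3 | intermediate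
16 | (1S,4S,5S,10R)-1,10-(isopropylidenedioxy)-11,12,13-trinorguaian-8-ol (C8 epimers) | C[C@H]1CC[C@]2(OC3(C)C)[C@H]1CCC(O)C[C@@]2(C)O3 | intermediate
17 | (1S,4S,5S,10R)-1,10-(isopropylidenedioxy)-11,12,13-trinorguaian-8-one | C[C@H]1CC[C@]2(OC3(C)C)[C@H]1CCC(=O)C[C@@]2(C)O3 | intermediate (not isolated)
18 | (1S,4S,5R,10R)-1,10-(isopropylidenedioxy)-11,12,13-trinorguai-6-en-8-one | C[C@H]1CC[C@]2(OC3(C)C)[C@H]1C=CC(=O)C[C@@]2(C)O3 | intermediate
19 | (1S,4S,5S,10R)-1,10-(isopropylidenedioxy)-8-(trimethylsilyloxy)-11,12,13-trinorguai-7-ene | C[C@H]1CC[C@]2(OC3(C)C)[C@H]1CC=C(O[Si](C)(C)C)C[C@@]2(C)O3 | intermediate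
20 | methyl pyruvate | CC(=O)C(=O)OC | starting material
21 | methyl (1S,4S,5S,7R,10R,11R)-1,10-(isopropylidenedioxy)-8-oxo-11-(trimethylsilyloxy)guaian-12-oate | C[C@H]1CC[C@]2(OC3(C)C)[C@H]1C[C@H]([C@@](C)(O[Si](C)(C)C)C(=O)OC)C(=O)C[C@@]2(C)O3 | intermediate (not isolated)
22 | methyl (1S,4S,5S,7R,10R,11R)-11-hydroxy-1,10-(isopropylidenedioxy)-8-oxoguaian-12-oate | C[C@H]1CC[C@]2(OC3(C)C)[C@H]1C[C@H]([C@@](C)(O)C(=O)OC)C(=O)C[C@@]2(C)O3 | intermediate
23 | (1S,4S,5S,7S,10R,11R)-1,10-(isopropylidenedioxy)guaiane-8,11,12-triol (C8 epimers) | C[C@H]1CC[C@]2(OC3(C)C)[C@H]1C[C@H]([C@@](C)(O)CO)C(O)C[C@@]2(C)O3 | intermediate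
24 | 1,10:11,12-bis(isopropylidenedioxy)guaian-8-ol (C8 epimers) | C[C@H]1CC[C@]2(OC3(C)C)[C@H]1C[C@H]([C@]4(C)COC(C)(C)O4)C(O)C[C@@]2(C)O3 | intermediate
25 | sodium O-[1,10:11,12-bis(isopropylidenedioxy)guaian-8-yl] dithiocarbonate | C[C@H]1CC[C@]2(OC3(C)C)[C@H]1C[C@H]([C@]4(C)COC(C)(C)O4)C(OC(=S)[S-])C[C@@]2(C)O3.[Na+] | intermediate (not isolated)
26 | O-[1,10:11,12-bis(isopropylidenedioxy)guaian-8-yl] S-methyl dithiocarbonate | C[C@H]1CC[C@]2(OC3(C)C)[C@H]1C[C@H]([C@]4(C)COC(C)(C)O4)C(OC(=S)SC)C[C@@]2(C)O3 | intermediate
27 | (1S,4S,5S,7R,10R,11R)-1,10:11,12-bis(isopropylidenedioxy)guaiane | C[C@H]1CC[C@]2(OC3(C)C)[C@H]1C[C@H]([C@]4(C)COC(C)(C)O4)CC[C@@]2(C)O3 | intermediate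
28 | (1S,4S,5S,7R,10R,11R)-guaiane-1,10,11,12-tetraol | C[C@H]1CC[C@]2(O)[C@H]1C[C@H]([C@@](C)(O)CO)CC[C@@]2(C)O | intermediate
29 | pyridinium (1S,4S,5S,7R,10R,11R)-1,10,11-trihydroxyguaian-12-yl sulfate | C[C@H]1CC[C@]2(O)[C@H]1C[C@H]([C@@](C)(O)COS(=O)(=O)[O-])CC[C@@]2(C)O.c1cc[nH+]cc1 | intermediate (not isolated)
30 | (1S,4S,5S,7R,10R,11R)-1,10,11-trihydroxyguaian-12-yl hydrogen sulfate | C[C@H]1CC[C@]2(O)[C@H]1C[C@H]([C@@](C)(O)COS(=O)(=O)O)CC[C@@]2(C)O | target

Total step count: 21. Longest linear sequence: 20 steps (3 → 30, steps 2–21); step 1 is a one-step branch that joins in step 4.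

Steps most likely to fail

Step 15. The catalyst may be slowed by the Lewis-basic acetonide or by traces of phosphine. The facial preference of the bicyclic enol silane may also oppose the catalyst, so that the syn/anti pairing of C7 and C11 erodes (mismatched double stereodifferentiation). The fallback replaces catalyst control by auxiliary control with a stoichiometric Lewis acid. It sets out from 19. trans-2-Phenylcyclohexyl pyruvate F1, of the handedness that delivers the 11R carbinol, is prepared from pyruvic acid and the commercial alcohol (DCC, DMAP). Enol silane 19 is added to it with SnCl4 in CH2Cl2 at −78 °C, a chelation-controlled Mukaiyama aldol addition in which the phenyl ring should screen the si face of the ketone. The product is the trans-2-phenylcyclohexyl ester analogue of 22 F2. LiAlH4, as in step 16, reduces ketone and ester, releases the auxiliary alcohol and brings the material back to the route at 23.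

Step 10. Osmylation of a hindered tetrasubstituted alkene may be slow, facial discrimination may be incomplete, and any erosion at C5 during a sluggish step 9 would be carried along. The fallback sets out from 12 and returns at 14, bypassing 13. The cis-diketone is cyclised directly by reductive pinacol coupling with SmI2 (HMPA, t-BuOH, THF, −78 °C → rt). The ketyl of the methyl ketone adds to the samarium-bound ring carbonyl, the samarium bridge between the two oxygens should favour the cis-diol, and the tether on the β face should favour the cis ring fusion. The conditions are neutral and fast, so C5 has no opportunity to epimerise. No compound outside the list is made (F0).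

Step 13. Desaturation may stop at the saturated ketone, run on to a dienone, or cost part of the acetonide at 70 °C. The fallback sets out from 16 and returns at 19, bypassing 18 and step 14. Dess–Martin oxidation gives ketone 17, which is isolated. Kinetic deprotonation with LDA in the presence of Me3SiCl (THF, −78 °C, internal quench) then silylates towards the less hindered C7 rather than the neopentyl C9. The price is possible contamination by the C8=C9 regioisomer, which would have to be removed after the aldol step. No compound outside the list is made (F0).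

Further compounds
F1 | step 15 | trans-2-phenylcyclohexyl pyruvate (one enantiomer; auxiliary stereochemistry not shown here or in F2) | CC(=O)C(=O)OC1CCCCC1c1ccccc1
F2 | step 15 | trans-2-phenylcyclohexyl (1S,4S,5S,7R,10R,11R)-11-hydroxy-1,10-(isopropylidenedioxy)-8-oxoguaian-12-oate | C[C@H]1CC[C@]2(OC3(C)C)[C@H]1C[C@H]([C@@](C)(O)C(=O)OC4CCCCC4c4ccccc4)C(=O)C[C@@]2(C)O3
F0 | step 10 | none | none
F0 | step 13 | none | none
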